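The pyran ring (C1, O2, C3, C4, C5, C9) and the cyclopentane ring (C5, C6, C7, C8, C9) are opened together, at C5–C9 and at C7–C8. The feature used is that C7 and C8 are neighbouring oxygen-bearing carbons and that C9 lies between C1 and C8, so C9 can act as a β-keto ester donor and C7 as a carbene-generated acyl anion. One operation (Michael addition, then crossed benzoin) turns an achiral, acyclic, furan-derived (E)-4-oxoenal ester of a 4-alkoxyacetoacetic acid into the cis-fused bicycle with C5, C8 and C9 set. The C4 ketone later brings in C11; C1 and C10 are acylated late.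

Key step: step 4

Convention: iridoid numbering is used (C1, O2, C3, C4, C5, C6, C7, C8, C9; C10 on C8; C11 on C4); β is the face of H5 and H9; PMB = 4-methoxybenzyl, TES = triethylsilyl, TBS = tert-butyldimethylsilyl.
Assumption: the absolute sense of induction of the carbene in step 4 cannot be assigned in advance; the two enantiomers of the salt are equally available, and the one that leads to 10 would be found by a test reaction.

Step 1
Reactants: 1 4-methoxybenzyl alcohol; 2 methyl 4-chloro-3-oxobutanoate
Product: 3 methyl 4-[(4-methoxybenzyl)oxy]-3-oxobutanoate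
Conditions: NaH (2.2 equiv), THF, 0 to 23 °C; aq. NH4Cl
Reagents that add atoms: none
Why: Williamson-type SN2 displacement of the α-chloro ketone chloride by the sodium alkoxide of 1 should be clean because the second equivalent of NaH holds the β-keto ester as its unreactive enolate.

Step 2
Reactants: 3 methyl 4-[(4-methoxybenzyl)oxy]-3-oxobutanoate; 4 furfuryl alcohol
Product: 5 furan-2-ylmethyl 4-[(4-methoxybenzyl)oxy]-3-oxobutanoate
Conditions: DMAP (0.2 equiv), toluene, reflux, 4 Å molecular sieves (methanol removal)
Reagents that add atoms: none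
Why: DMAP-catalysed transesterification of a β-keto ester is driven by removal of methanol and proceeds under neutral conditions that should spare the acid-sensitive furan.

Step 3
Reactants: 5 furan-2-ylmethyl 4-[(4-methoxybenzyl)oxy]-3-oxobutanoate
Product: 8 (E)-2,5-dioxopent-3-en-1-yl 4-[(4-methoxybenzyl)oxy]-3-oxobutanoate, via furan endoperoxide 6 (not isolated), via (Z)-oxoenal ester 7 (not isolated)
Conditions: O2, visible light, tetraphenylporphyrin (cat.), CH2Cl2, −78 °C; Me2S, −78 to 23 °C; concentrate; I2 (5 mol %), CH2Cl2, 23 °C
Reagents that add atoms: dioxygen, O=O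
Why: [4+2] cycloaddition of singlet oxygen to the furan gives endoperoxide 6, reduction of its O–O bond by Me2S unmasks the cis-oxoenal 7, and iodine-catalysed alkene isomerisation should give the more stable E isomer, the β-keto ester and the anisyl ether being inert to singlet oxygen.

Step 4
Reactants: 8 (E)-2,5-dioxopent-3-en-1-yl 4-[(4-methoxybenzyl)oxy]-3-oxobutanoate
Product: 10 cis-fused diketo lactone (C1 lactone C=O; C4 and C7 ketones; H5β; H9β; 8α-OH; 8β-CH2OPMB), via Michael adduct 9 (not isolated)
Conditions: i-Pr2NEt (0.2 equiv), CH2Cl2 (0.02 M), 0 °C until 8 is consumed; then cis-2-(pentafluorophenyl)-5a,10b-dihydro-4H,6H-indeno[2,1-b][1,2,4]triazolo[4,3-d][1,4]oxazin-2-ium tetrafluoroborate (10 mol %, of the handedness that delivers 10), 23 °C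
Reagents that add atoms: none
Why: The amine base forms the C9 enolate of the β-keto ester, which adds to C5 of the enal in a 6-exo-trig Michael closure that makes the δ-lactone ring of 9, attack at C5 being preferred over 7-endo attack at C6. Adduct 9 is configurationally labile at C9 (between two carbonyls) and at C5 (α to the C4 ketone, and through retro-Michael opening), so its stereoisomers should stay in equilibrium under the base. The carbene is added only after the enal is consumed, so that it cannot engage the enal as a homoenolate; it converts the C7 aldehyde into its Breslow enaminol, which attacks the C8 ketone in a 5-exo-trig crossed benzoin closure to form the cyclopentanone, the C4 ketone being out of reach because it would give a four-membered ring. The closest known reactions are one-pot Michael–crossed benzoin sequences of 1,3-dicarbonyl compounds with enals and triazolium-catalysed intramolecular aldehyde–ketone benzoin closures, including dynamic kinetic variants on ketones with a labile α centre. C5 and C9 are set by the chiral carbene, which should consume one enantiomer of the cis-disposed adduct faster than equilibration replenishes the other, and the fusion is cis because only that arrangement closes without strain and a trans isomer can epimerise at C5; C8 is set by the substrate, the closure placing the CH2OPMB arm on the open convex β face and the carbonyl oxygen on the concave α face beside C1. The step needs high dilution to suppress intermolecular benzoin and aldol paths, and the weak base keeps the C3 and C10 enolates, which could close by aldol onto C7, out of play.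

Step 5
Reactants: 10 cis-fused diketo lactone
Product: 11 7β,8α-diol keto lactone (C4 ketone and C1 lactone retained)
Conditions: Me4NBH(OAc)3 (4 equiv), MeCN/AcOH (1:1), −30 °C; aq. NaHCO3
Reagents that add atoms: none
Why: In this Saksena–Evans directed reduction the tertiary 8α-OH binds boron and delivers hydride to the α face of the adjacent C7 ketone, which should give the trans 7β alcohol, while the C4 ketone and the lactone have no suitably placed hydroxyl and should not be reduced by triacetoxyborohydride at this temperature.

Step 6
Reactants: 11 7β,8α-diol keto lactone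
Product: 12 7β,8α-bis(triethylsilyl) ether of 11
Conditions: TESOTf (3 equiv), 2,6-lutidine, CH2Cl2, −78 to 0 °C
Reagents that add atoms: triethylsilyl trifluoromethanesulfonate, CC[Si](CC)(CC)OS(=O)(=O)C(F)(F)F
Why: Silylation with a silyl triflate and a hindered pyridine base covers the secondary and the hindered tertiary alcohol without enolising the C4 ketone, and capping 8-OH removes the alkoxide that could trigger retro-aldol cleavage of C8–C9 in step 7.

Step 7
Reactants: 12 7β,8α-bis(triethylsilyl) ether
Product: 13 C3=C4 enol triflate (4-trifluoromethanesulfonyloxy-3-ene lactone)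
Conditions: KN(SiMe3)2 (1.1 equiv), THF, −78 °C; PhNTf2, −78 to −40 °C
Reagents that add atoms: N-phenylbis(trifluoromethanesulfonimide), O=S(=O)(N(c1ccccc1)S(=O)(=O)C(F)(F)F)C(F)(F)F
Why: Kinetic deprotonation should occur at the C3 methylene, which is activated by both the C4 ketone and the lactone oxygen and is far more accessible than the C5 methine, and O-sulfonylation of that enolate gives the vinyl triflate (enol triflate formation).

Step 8
Reactants: 13 C3=C4 enol triflate
Product: 14 4-(hydroxymethyl)-3-ene lactone (C11 alcohol)
Conditions: Bu3SnCH2OH (2 equiv), Pd(PPh3)4 (10 mol %), LiCl (6 equiv), 1,4-dioxane, 100 °C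
Reagents that add atoms: (tributylstannyl)methanol, CCCC[Sn](CCCC)(CCCC)CO
Why: Stille cross-coupling of a vinyl triflate under zerovalent palladium catalysis with LiCl transfers the hydroxymethyl group of the stannane selectively and installs C11 on C4 without moving the C3=C4 double bond.

Step 9
Reactants: 14 4-(hydroxymethyl)-3-ene lactone
Product: 15 C11 tert-butyldimethylsilyl ether of 14
Conditions: TBSCl, imidazole, CH2Cl2, 0 to 23 °C
Reagents that add atoms: tert-butyldimethylsilyl chloride, CC(C)(C)[Si](C)(C)Cl
Why: Standard silylation of the primary allylic alcohol gives a robust TBS ether, chosen so that C11–O survives the later DDQ step and is not acylated.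

Step 10
Reactants: 15 C11 silyl ether enol lactone
Product: 16 lactol (1β-OH as the expected major anomer)
Conditions: i-Bu2AlH (1.2 equiv), CH2Cl2, −78 °C; aq. sodium potassium tartrate
Reagents that add atoms: none
Why: Partial reduction of the enol lactone at low temperature stops at the aluminium hemiacetalate, as in the reduction of nepetalactone to nepetalactol, and the freed lactol should settle as the anomer with 1-OH trans to the fully substituted C8.

Step 11
Reactants: 16 lactol; 17 (S)-3-methylpentanoic acid
Product: 18 1β-O-[(S)-3-methylpentanoyl] acetal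
Conditions: DCC, DMAP (cat.), CH2Cl2, 0 to 23 °C
Reagents that add atoms: none
Why: Steglich esterification acylates the only free hydroxyl, and the ester is expected on the β face because the lactol anomers interconvert and the α face of C1 is shielded by C8 and its silyloxy group.

Step 12
Reactants: 18 1β-O-acyl acetal
Product: 19 C10 primary alcohol (PMB removed)
Conditions: DDQ (1.3 equiv), CH2Cl2/pH 7 phosphate buffer (10:1), 0 °C
Reagents that add atoms: none
Why: Oxidative cleavage of the electron-rich 4-methoxybenzyl ether by DDQ under buffered conditions should free the C10 alcohol without touching the silyl ethers, the acyloxy acetal or the enol ether.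

Step 13
Reactants: 20 p-coumaric acid
Product: 22 (E)-3-[4-(tert-butyldimethylsilyloxy)phenyl]acrylic acid, via bis-silylated coumarate 21 (not isolated)
Conditions: TBSCl (2.5 equiv), imidazole, DMF, 23 °C; then AcOH/THF/H2O, 23 °C
Reagents that add atoms: tert-butyldimethylsilyl chloride, CC(C)(C)[Si](C)(C)Cl
Why: Exhaustive silylation followed by selective hydrolysis of the far more labile silyl ester leaves the phenol masked as its TBS ether, a standard protection of a hydroxycinnamic acid.

Step 14
Reactants: 19 C10 primary alcohol; 22 (E)-3-[4-(tert-butyldimethylsilyloxy)phenyl]acrylic acid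
Product: 23 fully silylated target (10-O-coumaroyl ester with phenol TBS, 7-O and 8-O TES, 11-O TBS)
Conditions: DCC, DMAP, CH2Cl2, 23 °C
Reagents that add atoms: none
Why: Steglich esterification of the only free hydroxyl, the primary C10 alcohol, with the phenol-protected acid should proceed without affecting the E alkene or the C1 ester.

Step 15
Reactants: 23 fully silylated target
Product: 24 target compound CNP0241834.1
Conditions: HF·pyridine, pyridine, THF, 0 to 23 °C
Reagents that add atoms: none
Why: Buffered HF·pyridine cleaves all four silyl ethers by Si–F bond formation under mildly acidic, non-nucleophilic conditions that should avoid the acyl migration and acyloxy-acetal cleavage expected with basic fluoride.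

Compound list
1 | 4-methoxybenzyl alcohol | COc1ccc(CO)cc1 | starting material
2 | methyl 4-chloro-3-oxobutanoate | COC(=O)CC(=O)CCl | starting material
3 | methyl 4-[(4-methoxybenzyl)oxy]-3-oxobutanoate | COC(=O)CC(=O)COCc1ccc(OC)cc1 | intermediate
4 | furfuryl alcohol (furan-2-ylmethanol) | OCc1ccco1 | starting material
5 | furan-2-ylmethyl 4-[(4-methoxybenzyl)oxy]-3-oxobutanoate | O=C(CC(=O)COCc1ccc(OC)cc1)OCc1ccco1 | intermediate
6 | furan endoperoxide, (2,3,7-trioxabicyclo[2.2.1]hept-5-en-1-yl)methyl 4-[(4-methoxybenzyl)oxy]-3-oxobutanoate (racemic) | O=C(CC(=O)COCc1ccc(OC)cc1)OCC12OOC(O1)C=C2 | intermediate (not isolated)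
7 | (Z)-2,5-dioxopent-3-en-1-yl 4-[(4-methoxybenzyl)oxy]-3-oxobutanoate | O=C/C=C\C(=O)COC(=O)CC(=O)COCc1ccc(OC)cc1 | intermediate (not isolated)
8 | (E)-2,5-dioxopent-3-en-1-yl 4-[(4-methoxybenzyl)oxy]-3-oxobutanoate | O=C/C=C/C(=O)COC(=O)CC(=O)COCc1ccc(OC)cc1 | intermediate
9 | Michael adduct, 3-{[(4-methoxybenzyl)oxy]acetyl}-4-(2-oxoethyl)dihydro-2H-pyran-2,5(6H)-dione (equilibrating stereoisomers at C5 and C9) | O=CCC1C(=O)COC(=O)C1C(=O)COCc1ccc(OC)cc1 | intermediate (not isolated)
10 | cis-fused diketo lactone, 7-hydroxy-7-{[(4-methoxybenzyl)oxy]methyl}tetrahydrocyclopenta[c]pyran-1,4,6(3H)-trione; iridoid numbering: C1 lactone C=O, C4 and C7 ketones, H5β, H9β, 8α-OH, 8β-CH2OPMB | O=C1OCC(=O)[C@H]2CC(=O)[C@](O)(COCc3ccc(OC)cc3)[C@@H]12 | intermediate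
11 | 7β,8α-diol keto lactone (as 10 with C7 reduced; 7-OH trans to 8-OH) | O=C1OCC(=O)[C@H]2C[C@H](O)[C@](O)(COCc3ccc(OC)cc3)[C@@H]12 | intermediate
12 | 7β,8α-bis(triethylsilyl) ether of 11 | O=C1OCC(=O)[C@H]2C[C@H](O[Si](CC)(CC)CC)[C@](O[Si](CC)(CC)CC)(COCc3ccc(OC)cc3)[C@@H]12 | intermediate
13 | C3=C4 enol triflate of 12 (4-OTf, 3-ene, C1 lactone) | O=C1OC=C(OS(=O)(=O)C(F)(F)F)[C@H]2C[C@H](O[Si](CC)(CC)CC)[C@](O[Si](CC)(CC)CC)(COCc3ccc(OC)cc3)[C@@H]12 | intermediate
14 | 4-(hydroxymethyl)-3-ene lactone (free C11-OH; 7,8-bis-OTES; 10-OPMB) | O=C1OC=C(CO)[C@H]2C[C@H](O[Si](CC)(CC)CC)[C@](O[Si](CC)(CC)CC)(COCc3ccc(OC)cc3)[C@@H]12 | intermediate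
15 | C11 tert-butyldimethylsilyl ether of 14 | O=C1OC=C(CO[Si](C)(C)C(C)(C)C)[C@H]2C[C@H](O[Si](CC)(CC)CC)[C@](O[Si](CC)(CC)CC)(COCc3ccc(OC)cc3)[C@@H]12 | intermediate
16 | lactol of 15, drawn as the 1β-OH anomer | O[C@@H]1OC=C(CO[Si](C)(C)C(C)(C)C)[C@H]2C[C@H](O[Si](CC)(CC)CC)[C@](O[Si](CC)(CC)CC)(COCc3ccc(OC)cc3)[C@@H]12 | intermediate
17 | (S)-3-methylpentanoic acid | CC[C@H](C)CC(=O)O | starting material
18 | 1β-O-[(S)-3-methylpentanoyl] acetal (7,8-bis-OTES; 11-OTBS; 10-OPMB) | CC[C@H](C)CC(=O)O[C@@H]1OC=C(CO[Si](C)(C)C(C)(C)C)[C@H]2C[C@H](O[Si](CC)(CC)CC)[C@](O[Si](CC)(CC)CC)(COCc3ccc(OC)cc3)[C@@H]12 | intermediate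
19 | C10 primary alcohol (as 18 with PMB removed) | CC[C@H](C)CC(=O)O[C@@H]1OC=C(CO[Si](C)(C)C(C)(C)C)[C@H]2C[C@H](O[Si](CC)(CC)CC)[C@](O[Si](CC)(CC)CC)(CO)[C@@H]12 | intermediate
20 | p-coumaric acid, (E)-3-(4-hydroxyphenyl)acrylic acid | OC(=O)/C=C/c1ccc(O)cc1 | starting material
21 | tert-butyldimethylsilyl (E)-3-[4-(tert-butyldimethylsilyloxy)phenyl]acrylate | CC(C)(C)[Si](C)(C)OC(=O)/C=C/c1ccc(O[Si](C)(C)C(C)(C)C)cc1 | intermediate (not isolated)
22 | (E)-3-[4-(tert-butyldimethylsilyloxy)phenyl]acrylic acid | OC(=O)/C=C/c1ccc(O[Si](C)(C)C(C)(C)C)cc1 | intermediate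
23 | fully silylated target (10-O-[(E)-4-(TBS-oxy)cinnamoyl]; 7,8-bis-OTES; 11-OTBS; 1β-O-acyl) | CC[C@H](C)CC(=O)O[C@@H]1OC=C(CO[Si](C)(C)C(C)(C)C)[C@H]2C[C@H](O[Si](CC)(CC)CC)[C@](O[Si](CC)(CC)CC)(COC(=O)/C=C/c3ccc(O[Si](C)(C)C(C)(C)C)cc3)[C@@H]12 | intermediate
24 | CNP0241834.1 | CC[C@H](C)CC(=O)O[C@@H]1OC=C(CO)[C@H]2C[C@H](O)[C@](O)(COC(=O)/C=C/c3ccc(O)cc3)[C@@H]12 | target

Total step count: 15. Longest linear sequence: 14 steps (steps 1–12, 14 and 15); step 13 is a one-step branch.

Steps most likely to fail

Step 4. The adduct may equilibrate too slowly, or the carbene may discriminate its enantiomers too weakly, so that the closure falls back to a simple kinetic resolution with low enantiomeric purity. The C8 ketone may also be attacked on the wrong face, or C9 may condense onto the C4 ketone before the Michael addition. Fallback: starting from 8, C5 would be set by iminium catalysis instead of by the carbene. Diphenylprolinol trimethylsilyl ether (20 mol %, the antipode that gives H5 β) with NaOAc in CHCl3 should induce an enantioselective intramolecular Michael addition to the C5-configured Michael adduct F1. The triazolium salt (matched enantiomer), present in the same flask, should then close F1 by the crossed benzoin before C5 erodes. This amine–carbene relay is the established form of the Michael–benzoin sequence, and it returns to the route at 10.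

Step 7. Deprotonation may occur at C5 or C9 instead of C3, or the enolate may fragment, giving regioisomeric triflates or decomposition. Fallback: starting from 12, soft enolisation with TMSOTf and Et3N in CH2Cl2 at 0 °C should give, under thermodynamic control, the oxygen-substituted C3=C4 trimethylsilyl enol ether F2, which can be purified and checked for regiochemistry. Fluoride-triggered triflation of F2 (CsF, PhNTf2, 1,2-dimethoxyethane, 23 °C) then releases the enolate regiospecifically without a strong amide base and rejoins the route at 13.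

Step 5. Hydride may be delivered to the activated C4 ketone as well as to C7, or facial selectivity at C7 may be poor. Fallback: starting from 10, the C4 ketone would be taken out of play before the reduction. N-(trimethylsilyl)imidazole should cap the tertiary alcohol to give the 8-O-trimethylsilyl ether F3. KN(SiMe3)2 and PhNTf2 should then convert the more acidic C3–H/C4 ketone side into the enol triflate F4. Mild hydrolysis (AcOH/THF/H2O) removes the trimethylsilyl group to give the hydroxy ketone triflate F5. The same Me4NBH(OAc)3 reduction, now facing a single ketone, should give the 7β,8α-diol triflate F6, and TESOTf with 2,6-lutidine rejoins the route at 13.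

Further compounds
F1 | step 4 | C5-configured Michael adduct, 3-{[(4-methoxybenzyl)oxy]acetyl}-4-(2-oxoethyl)dihydro-2H-pyran-2,5(6H)-dione with the C5 configuration of 10 | O=CC[C@@H]1C(=O)COC(=O)C1C(=O)COCc1ccc(OC)cc1
F2 | step 7 | C3=C4 trimethylsilyl enol ether of 12 | O=C1OC=C(O[Si](C)(C)C)[C@H]2C[C@H](O[Si](CC)(CC)CC)[C@](O[Si](CC)(CC)CC)(COCc3ccc(OC)cc3)[C@@H]12
F3 | step 5 | 8-O-trimethylsilyl ether of 10 | O=C1OCC(=O)[C@H]2CC(=O)[C@](O[Si](C)(C)C)(COCc3ccc(OC)cc3)[C@@H]12
F4 | step 5 | C3=C4 enol triflate of F3 (C7 ketone retained) | O=C1OC=C(OS(=O)(=O)C(F)(F)F)[C@H]2CC(=O)[C@](O[Si](C)(C)C)(COCc3ccc(OC)cc3)[C@@H]12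
F5 | step 5 | 8α-hydroxy C7-ketone enol triflate | O=C1OC=C(OS(=O)(=O)C(F)(F)F)[C@H]2CC(=O)[C@](O)(COCc3ccc(OC)cc3)[C@@H]12
F6 | step 5 | 7β,8α-diol enol triflate | O=C1OC=C(OS(=O)(=O)C(F)(F)F)[C@H]2C[C@H](O)[C@](O)(COCc3ccc(OC)cc3)[C@@H]12
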